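**Retrosynthetic overview**
1. Kazinol D ⇐ desilylation of 20 ⇐ aromatic Claisen rearrangement of the ring-A 4-O-prenyl ether 18. The 1,1-dimethylallyl group is made last, so no terminal vinyl group is present during hydroboration.
2. The ring-B C5-prenyl group ⇐ Br/Li exchange and prenyl bromide on the bromide that survives the fragment union (16).
3. The propane tether ⇐ B-alkyl Suzuki coupling of the 9-BBN adduct of allylarene 13 with the C6–Br bond of 5,6-dibromochromanol 7.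
4. 7 ⇐ 4,5-dibromocatechol + 3-chloro-3-methylbutyne (propargyl-ether Claisen/oxa-6π, then C=C hydrogenation). 13 ⇐ 4-bromoresorcinol (O-prenylation, TIPS, allyl Suzuki).
5. Ring order: both benzene rings are bought. The only ring formed is the pyran, as a 2H-pyran in step 2 and saturated in step 3.

Assumption: the target SMILES has no stereocentre and no stereogenic C=C, so kazinol D is achiral and "single enantiomer" calls for no stereocontrol.

**Step 1**
Reactants: 1 4,5-dibromobenzene-1,2-diol; 2 3-chloro-3-methylbut-1-yne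
Product: 3 4,5-dibromo-2-[(2-methylbut-3-yn-2-yl)oxy]phenol
Conditions: 1 (1.5 equiv), 2 (1.0 equiv), DBU (1.1 equiv), CuCl2·2H2O (1 mol %), MeCN, 0 °C → rt, Ar
Reagents that add atoms: none
Why: Cu-catalysed O-propargylation of a phenoxide with a tertiary propargyl chloride; 1 is C2-symmetric, so either OH gives the same mono-ether, and excess 1 with the bulk of the first ether suppresses the bis-ether.

**Step 2**
Reactants: 3 4,5-dibromo-2-[(2-methylbut-3-yn-2-yl)oxy]phenol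
Product: 6 5,6-dibromo-2,2-dimethyl-2H-chromen-8-ol, via 4,5-dibromo-3-(3-methylbuta-1,2-dien-1-yl)benzene-1,2-diol 4 (not isolated), via (6E)-4,5-dibromo-2-hydroxy-6-(3-methylbut-2-en-1-ylidene)cyclohexa-2,4-dien-1-one 5 (not isolated)
Conditions: PhNEt2, 185 °C, 3 h
Reagents that add atoms: none
Why: Aryl propargyl ether Claisen rearrangement to the only free ortho carbon gives allenylphenol 4, and its 1,5-H shift to o-quinone methide 5 followed by oxa-6π electrocyclisation closes the pyran ring; no stereocentre is formed.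

**Step 3**
Reactants: 6 5,6-dibromo-2,2-dimethyl-2H-chromen-8-ol
Product: 7 5,6-dibromo-2,2-dimethylchroman-8-ol
Conditions: H2 (1 atm), PtO2 (3 mol %), EtOAc, rt, stopped after 1 equiv H2
Reagents that add atoms: none
Why: Catalytic hydrogenation of the cis-disubstituted chromene C=C over Pt in neutral medium, which leaves aryl C–Br bonds intact.

**Step 4**
Reactants: 8 4-bromobenzene-1,3-diol; 9 1-bromo-3-methylbut-2-ene (prenyl bromide)
Product: 10 2-bromo-5-[(3-methylbut-2-en-1-yl)oxy]phenol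
Conditions: 9 (1.0 equiv), K2CO3 (1.0 equiv), acetone, 0 °C → rt
Reagents that add atoms: none
Why: Williamson ether synthesis that favours the unhindered OH para to Br, because the OH ortho to Br is shielded and its phenoxide is less nucleophilic; the minor isomer and the bis-ether are removed by chromatography.

**Step 5**
Reactants: 10 2-bromo-5-[(3-methylbut-2-en-1-yl)oxy]phenol
Product: 11 {2-bromo-5-[(3-methylbut-2-en-1-yl)oxy]phenoxy}triisopropylsilane
Conditions: TIPSCl, imidazole, DMF, rt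
Reagents that add atoms: chlorotri(propan-2-yl)silane (TIPSCl), CC(C)[Si](Cl)(C(C)C)C(C)C
Why: Standard phenol silylation; the bulky, base-stable TIPS ether survives both Suzuki steps and n-BuLi and later shields C3 in the Claisen step.

**Step 6**
Reactants: 11 {2-bromo-5-[(3-methylbut-2-en-1-yl)oxy]phenoxy}triisopropylsilane; 12 2-allyl-4,4,5,5-tetramethyl-1,3,2-dioxaborolane
Product: 13 {2-allyl-5-[(3-methylbut-2-en-1-yl)oxy]phenoxy}triisopropylsilane
Conditions: 12 (1.5 equiv), Pd(OAc)2 (3 mol %), SPhos (6 mol %), K3PO4, THF/H2O 10:1, 60 °C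
Reagents that add atoms: none
Why: Suzuki–Miyaura allylation of the single aryl bromide; it avoids an o-silyloxy aryllithium (retro-Brook risk), and the trisubstituted aryl prenyl ether ionises far more slowly with Pd(0) than an allyl ether would.

**Step 7**
Reactants: 13 {2-allyl-5-[(3-methylbut-2-en-1-yl)oxy]phenoxy}triisopropylsilane; 7 5,6-dibromo-2,2-dimethylchroman-8-ol
Product: 15 5-bromo-2,2-dimethyl-6-(3-{4-[(3-methylbut-2-en-1-yl)oxy]-2-[(triisopropylsilyl)oxy]phenyl}propyl)chroman-8-ol, via 9-(3-{4-[(3-methylbut-2-en-1-yl)oxy]-2-[(triisopropylsilyl)oxy]phenyl}propyl)-9-borabicyclo[3.3.1]nonane 14 (not isolated)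
Conditions: 9-BBN-H (1.1 equiv), THF, 0 °C → rt, 3 h; then 7 (1.0 equiv), Pd(dppf)Cl2·CH2Cl2 (5 mol %), 3 M aq. K3PO4 (4 equiv), DMF, 60 °C
Reagents that add atoms: none
Why: 9-BBN hydroborates the monosubstituted allyl C=C (anti-Markovnikov) much faster than the trisubstituted prenyl C=C, and in the B-alkyl Suzuki–Miyaura coupling Pd(0) inserts into C6–Br (open C7–H flank, meta to the phenoxide) rather than C5–Br (flanked on both sides, para to O−).

**Step 8**
Reactants: 15 5-bromo-2,2-dimethyl-6-(3-{4-[(3-methylbut-2-en-1-yl)oxy]-2-[(triisopropylsilyl)oxy]phenyl}propyl)chroman-8-ol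
Product: 16 8-O-triisopropylsilyl ether of 15
Conditions: TIPSCl, imidazole, DMF, rt
Reagents that add atoms: chlorotri(propan-2-yl)silane (TIPSCl), CC(C)[Si](Cl)(C(C)C)C(C)C
Why: Phenol silylation removes the only acidic proton before the organolithium step.

**Step 9**
Reactants: 16 8-O-triisopropylsilyl ether of 15; 9 1-bromo-3-methylbut-2-ene
Product: 18 5-(3-methylbut-2-en-1-yl) analogue of 16 (prenyl in place of Br), via 5-lithio analogue of 16 (Li in place of Br) 17 (not isolated)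
Conditions: n-BuLi (1.1 equiv), THF, −78 °C, 30 min; then 9 (1.5 equiv), −78 → 0 °C
Reagents that add atoms: none
Why: Bromine–lithium exchange is insensitive to the two ortho substituents and faster than any deprotonation at −78 °C, and the hindered aryllithium alkylates prenyl bromide at the primary carbon (SN2, not SN2′).

**Step 10**
Reactants: 18 5-(3-methylbut-2-en-1-yl) analogue of 16
Product: 20 4-{3-[2,2-dimethyl-5-(3-methylbut-2-en-1-yl)-8-(triisopropylsilyloxy)chroman-6-yl]propyl}-2-(2-methylbut-3-en-2-yl)-5-[(triisopropylsilyl)oxy]phenol, via 4-{3-[2,2-dimethyl-5-(3-methylbut-2-en-1-yl)-8-(triisopropylsilyloxy)chroman-6-yl]propyl}-6-(2-methylbut-3-en-2-yl)-3-[(triisopropylsilyl)oxy]cyclohexa-2,4-dien-1-one 19 (not isolated)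
Conditions: PhNEt2 (degassed), 190 °C, sealed tube, 3 h
Reagents that add atoms: none
Why: Aromatic Claisen [3,3] rearrangement with allyl inversion turns O–CH2CH=CMe2 into C–CMe2CH=CH2, bonding at C5 because C3 is buried between OTIPS and the ether oxygen; dienone 19 tautomerises, so its transient sp3 carbon leaves no stereocentre.

**Step 11**
Reactants: 20 4-{3-[2,2-dimethyl-5-(3-methylbut-2-en-1-yl)-8-(triisopropylsilyloxy)chroman-6-yl]propyl}-2-(2-methylbut-3-en-2-yl)-5-[(triisopropylsilyl)oxy]phenol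
Product: 21 kazinol D, 4-{3-[8-hydroxy-2,2-dimethyl-5-(3-methylbut-2-en-1-yl)chroman-6-yl]propyl}-6-(2-methylbut-3-en-2-yl)benzene-1,3-diol
Conditions: TBAF (2.5 equiv), AcOH (2.5 equiv), THF, 0 °C → rt
Reagents that add atoms: none
Why: Buffered fluoride desilylation cleaves both aryl TIPS ethers without acid, so neither the prenyl group nor the o-(1,1-dimethylallyl)phenol can cyclise.

**Compound list**
1 | 4,5-dibromobenzene-1,2-diol | Oc1cc(Br)c(Br)cc1O | starting material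
2 | 3-chloro-3-methylbut-1-yne | C#CC(C)(C)Cl | starting material
3 | 4,5-dibromo-2-[(2-methylbut-3-yn-2-yl)oxy]phenol | C#CC(C)(C)Oc1cc(Br)c(Br)cc1O | intermediate
4 | 4,5-dibromo-3-(3-methylbuta-1,2-dien-1-yl)benzene-1,2-diol (formed in situ) | CC(C)=C=Cc1c(O)c(O)cc(Br)c1Br | intermediate
5 | (6E)-4,5-dibromo-2-hydroxy-6-(3-methylbut-2-en-1-ylidene)cyclohexa-2,4-dien-1-one (formed in situ) | CC(C)=C/C=C1\C(=O)C(O)=CC(Br)=C1Br | intermediate
6 | 5,6-dibromo-2,2-dimethyl-2H-chromen-8-ol | CC1(C)C=Cc2c(O1)c(O)cc(Br)c2Br | intermediate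
7 | 5,6-dibromo-2,2-dimethylchroman-8-ol | CC1(C)CCc2c(O1)c(O)cc(Br)c2Br | intermediate
8 | 4-bromobenzene-1,3-diol | Oc1ccc(Br)c(O)c1 | starting material
9 | 1-bromo-3-methylbut-2-ene | CC(C)=CCBr | starting material
10 | 2-bromo-5-[(3-methylbut-2-en-1-yl)oxy]phenol | CC(C)=CCOc1ccc(Br)c(O)c1 | intermediate
11 | {2-bromo-5-[(3-methylbut-2-en-1-yl)oxy]phenoxy}triisopropylsilane | CC(C)=CCOc1ccc(Br)c(O[Si](C(C)C)(C(C)C)C(C)C)c1 | intermediate
12 | 2-allyl-4,4,5,5-tetramethyl-1,3,2-dioxaborolane | C=CCB1OC(C)(C)C(C)(C)O1 | starting material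
13 | {2-allyl-5-[(3-methylbut-2-en-1-yl)oxy]phenoxy}triisopropylsilane | C=CCc1ccc(OCC=C(C)C)cc1O[Si](C(C)C)(C(C)C)C(C)C | intermediate
14 | B-alkyl-9-BBN adduct of 13 (formed in situ) | CC(C)=CCOc1ccc(CCCB2C3CCCC2CCC3)c(O[Si](C(C)C)(C(C)C)C(C)C)c1 | intermediate
15 | 5-bromo-6-(3-arylpropyl)-2,2-dimethylchroman-8-ol (aryl = 4-prenyloxy-2-TIPSO-phenyl) | CC(C)=CCOc1ccc(CCCc2cc(O)c3OC(C)(C)CCc3c2Br)c(O[Si](C(C)C)(C(C)C)C(C)C)c1 | intermediate
16 | 8-O-TIPS ether of 15 | CC(C)=CCOc1ccc(CCCc2cc(O[Si](C(C)C)(C(C)C)C(C)C)c3OC(C)(C)CCc3c2Br)c(O[Si](C(C)C)(C(C)C)C(C)C)c1 | intermediate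
17 | 5-lithio analogue of 16 (formed in situ) | CC(C)=CCOc1ccc(CCCc2cc(O[Si](C(C)C)(C(C)C)C(C)C)c3OC(C)(C)CCc3c2[Li])c(O[Si](C(C)C)(C(C)C)C(C)C)c1 | intermediate
18 | 5-prenyl analogue of 16 | CC(C)=CCOc1ccc(CCCc2cc(O[Si](C(C)C)(C(C)C)C(C)C)c3OC(C)(C)CCc3c2CC=C(C)C)c(O[Si](C(C)C)(C(C)C)C(C)C)c1 | intermediate
19 | ortho-dienone of the Claisen step (formed in situ, racemic at its transient sp3 carbon) | C=CC(C)(C)C1C=C(CCCc2cc(O[Si](C(C)C)(C(C)C)C(C)C)c3OC(C)(C)CCc3c2CC=C(C)C)C(O[Si](C(C)C)(C(C)C)C(C)C)=CC1=O | intermediate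
20 | 2,8′-bis-O-TIPS kazinol D | C=CC(C)(C)c1cc(CCCc2cc(O[Si](C(C)C)(C(C)C)C(C)C)c3OC(C)(C)CCc3c2CC=C(C)C)c(O[Si](C(C)C)(C(C)C)C(C)C)cc1O | intermediate
21 | kazinol D (achiral) | C=CC(C)(C)c1cc(CCCc2cc(O)c3c(c2CC=C(C)C)CCC(C)(C)O3)c(O)cc1O | target

**Step count**
Total step count: 11.
Longest linear sequence: 8 steps (1 → 3 → 6 → 7 → 15 → 16 → 18 → 20 → 21). The ring-A branch (8 → 10 → 11 → 13) has 3 steps before the union.

**Steps most likely to fail**

*Step 7 (telling the two C–Br bonds of 7 apart).* The fallback makes the halogens themselves different.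
- It sets out from 2, which alkylates commercial catechol in place of 1 (DBU, cat. CuCl2, MeCN) to give 2-[(2-methylbut-3-yn-2-yl)oxy]phenol F5.
- Heating in PhNEt2 takes F5 through 3-(3-methylbuta-1,2-dien-1-yl)benzene-1,2-diol F6 and (6Z)-2-hydroxy-6-(3-methylbut-2-en-1-ylidene)cyclohexa-2,4-dien-1-one F7 to 2,2-dimethyl-2H-chromen-8-ol F8. H2 over Pd/C then gives 2,2-dimethylchroman-8-ol F9.
- NBS (MeCN, 0 °C) brominates para to the free phenol to give 5-bromo-2,2-dimethylchroman-8-ol F10, and TIPSCl/imidazole gives [(5-bromo-2,2-dimethylchroman-8-yl)oxy]triisopropylsilane F11.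
- NIS with cat. TFA iodinates para to the ring oxygen, since C7 is shielded by OTIPS, to give [(5-bromo-6-iodo-2,2-dimethylchroman-8-yl)oxy]triisopropylsilane F12.
- Borane 14 then couples with the C–I bond alone at room temperature (Pd(dppf)Cl2, aq. K3PO4), and the route is rejoined at 16.

*Step 10 (C5 versus C3 in the late Claisen, and thermal damage to an advanced compound).* The fallback moves the rearrangement to the small bromide and swaps the roles of the coupling partners, so that 9-BBN never meets the new vinyl group.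
- It sets out from 11. Heating (PhNEt2, 190 °C) gives, through 4-bromo-6-(2-methylbut-3-en-2-yl)-3-[(triisopropylsilyl)oxy]cyclohexa-2,4-dien-1-one F13, the phenol 4-bromo-2-(2-methylbut-3-en-2-yl)-5-[(triisopropylsilyl)oxy]phenol F14, whose regioisomer can be removed on scale.
- TBSCl/imidazole converts F14 into {4-bromo-2-(2-methylbut-3-en-2-yl)-5-[(triisopropylsilyl)oxy]phenoxy}(tert-butyl)dimethylsilane F15.
- In parallel, 7 and 12 are coupled at C6–Br under the conditions of step 6 to give 6-allyl-5-bromo-2,2-dimethylchroman-8-ol F16, and TIPSCl gives [(6-allyl-5-bromo-2,2-dimethylchroman-8-yl)oxy]triisopropylsilane F17.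
- n-BuLi gives the 5-lithio compound [(6-allyl-5-lithio-2,2-dimethylchroman-8-yl)oxy]triisopropylsilane F18, and 9 gives {[6-allyl-2,2-dimethyl-5-(3-methylbut-2-en-1-yl)chroman-8-yl]oxy}triisopropylsilane F19.
- 9-BBN adds only to the allyl group to give the B-alkyl-9-BBN adduct of F19 F20. Its Suzuki coupling with F15 gives 2,8′-bis-O-TIPS-4-O-TBS kazinol D F21.
- TBAF/AcOH brings the route back at 21.

*Step 4 (which OH of 8 is alkylated).* The fallback replaces steric discrimination with hydrogen-bond discrimination.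
- It sets out from 9, which alkylates commercial 2,4-dihydroxybenzaldehyde (K2CO3, acetone). The 2-OH is locked in a hydrogen bond to the formyl group, so only 2-hydroxy-4-[(3-methylbut-2-en-1-yl)oxy]benzaldehyde F1 forms.
- TIPSCl/imidazole gives 4-[(3-methylbut-2-en-1-yl)oxy]-2-[(triisopropylsilyl)oxy]benzaldehyde F2, and NaBH4 gives {4-[(3-methylbut-2-en-1-yl)oxy]-2-[(triisopropylsilyl)oxy]phenyl}methanol F3.
- PPh3/CCl4 gives {2-(chloromethyl)-5-[(3-methylbut-2-en-1-yl)oxy]phenoxy}triisopropylsilane F4.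
- CuI-catalysed coupling of F4 with vinylmagnesium bromide (THF, −20 °C) brings the route back at 13.

**Further compounds**
F1 | step 4 | 2-hydroxy-4-[(3-methylbut-2-en-1-yl)oxy]benzaldehyde | CC(C)=CCOc1ccc(C=O)c(O)c1
F2 | step 4 | 4-[(3-methylbut-2-en-1-yl)oxy]-2-[(triisopropylsilyl)oxy]benzaldehyde | CC(C)=CCOc1ccc(C=O)c(O[Si](C(C)C)(C(C)C)C(C)C)c1
F3 | step 4 | {4-[(3-methylbut-2-en-1-yl)oxy]-2-[(triisopropylsilyl)oxy]phenyl}methanol | CC(C)=CCOc1ccc(CO)c(O[Si](C(C)C)(C(C)C)C(C)C)c1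
F4 | step 4 | {2-(chloromethyl)-5-[(3-methylbut-2-en-1-yl)oxy]phenoxy}triisopropylsilane | CC(C)=CCOc1ccc(CCl)c(O[Si](C(C)C)(C(C)C)C(C)C)c1
F5 | step 7 | 2-[(2-methylbut-3-yn-2-yl)oxy]phenol | C#CC(C)(C)Oc1ccccc1O
F6 | step 7 | 3-(3-methylbuta-1,2-dien-1-yl)benzene-1,2-diol | CC(C)=C=Cc1cccc(O)c1O
F7 | step 7 | (6Z)-2-hydroxy-6-(3-methylbut-2-en-1-ylidene)cyclohexa-2,4-dien-1-one | CC(C)=C/C=C1\C(=O)C(O)=CC=C1
F8 | step 7 | 2,2-dimethyl-2H-chromen-8-ol | CC1(C)C=Cc2cccc(O)c2O1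
F9 | step 7 | 2,2-dimethylchroman-8-ol | CC1(C)CCc2cccc(O)c2O1
F10 | step 7 | 5-bromo-2,2-dimethylchroman-8-ol | CC1(C)CCc2c(Br)ccc(O)c2O1
F11 | step 7 | [(5-bromo-2,2-dimethylchroman-8-yl)oxy]triisopropylsilane | CC1(C)CCc2c(Br)ccc(O[Si](C(C)C)(C(C)C)C(C)C)c2O1
F12 | step 7 | [(5-bromo-6-iodo-2,2-dimethylchroman-8-yl)oxy]triisopropylsilane | CC1(C)CCc2c(Br)c(I)cc(O[Si](C(C)C)(C(C)C)C(C)C)c2O1
F13 | step 10 | 4-bromo-6-(2-methylbut-3-en-2-yl)-3-[(triisopropylsilyl)oxy]cyclohexa-2,4-dien-1-one | C=CC(C)(C)C1C=C(Br)C(O[Si](C(C)C)(C(C)C)C(C)C)=CC1=O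
F14 | step 10 | 4-bromo-2-(2-methylbut-3-en-2-yl)-5-[(triisopropylsilyl)oxy]phenol | C=CC(C)(C)c1cc(Br)c(O[Si](C(C)C)(C(C)C)C(C)C)cc1O
F15 | step 10 | {4-bromo-2-(2-methylbut-3-en-2-yl)-5-[(triisopropylsilyl)oxy]phenoxy}(tert-butyl)dimethylsilane | C=CC(C)(C)c1cc(Br)c(O[Si](C(C)C)(C(C)C)C(C)C)cc1O[Si](C)(C)C(C)(C)C
F16 | step 10 | 6-allyl-5-bromo-2,2-dimethylchroman-8-ol | C=CCc1cc(O)c2OC(C)(C)CCc2c1Br
F17 | step 10 | [(6-allyl-5-bromo-2,2-dimethylchroman-8-yl)oxy]triisopropylsilane | C=CCc1cc(O[Si](C(C)C)(C(C)C)C(C)C)c2OC(C)(C)CCc2c1Br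
F18 | step 10 | [(6-allyl-5-lithio-2,2-dimethylchroman-8-yl)oxy]triisopropylsilane | C=CCc1cc(O[Si](C(C)C)(C(C)C)C(C)C)c2OC(C)(C)CCc2c1[Li]
F19 | step 10 | {[6-allyl-2,2-dimethyl-5-(3-methylbut-2-en-1-yl)chroman-8-yl]oxy}triisopropylsilane | C=CCc1cc(O[Si](C(C)C)(C(C)C)C(C)C)c2OC(C)(C)CCc2c1CC=C(C)C
F20 | step 10 | B-alkyl-9-BBN adduct of F19 | CC(C)=CCc1c(CCCB2C3CCCC2CCC3)cc(O[Si](C(C)C)(C(C)C)C(C)C)c2OC(C)(C)CCc12
F21 | step 10 | 2,8′-bis-O-TIPS-4-O-TBS kazinol D | C=CC(C)(C)c1cc(CCCc2cc(O[Si](C(C)C)(C(C)C)C(C)C)c3OC(C)(C)CCc3c2CC=C(C)C)c(O[Si](C(C)C)(C(C)C)C(C)C)cc1O[Si](C)(C)C(C)(C)C
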